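**Retrosynthetic overview**
Numbering: C1–C15 are the atoms of the target's bicyclo[9.3.1]pentadecane core and keep these numbers in every intermediate; ring A = cyclohexene (C1, C11, C12, C13, C14, C15), ring B = twelve-membered ring (C1 to C11 plus C15).
Enabling feature: in ring A the atoms HO2C–C15–C11–C12=C13 form a γ,δ-unsaturated acid, and C13 is tied to C15 through C14–C1; the allylic ester that a Claisen disconnection of C15–C11 requires is therefore a six-membered lactone (O on C13) bridging C1 and C13 of a 14-membered carbocycle.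
Key disconnection: C15–C11 by transannular Ireland–Claisen rearrangement of that lactone (22); it closes ring A last, contracts the 14-membered ring to ring B, creates quaternary C15 and C11, frees CO2H and erases the relay centre C13.
Stereo relay: C13–O by Brown allylation (the only external chiral source) → C1 by trans conjugate addition to the dihydropyranone → C15 and C11 together in the key step.
Ring order: dihydropyranone (ring-closing metathesis) → 14-membered carbocycle (sulfone alkylation, C5–C6) → ring A; carbon sources are nerol (C6–C11), an iodo ylide and CO (C12, CH2OH, C13), two allyl units, acryloyl chloride, methacrolein and homoprenyl bromide.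

Key step: step 18

Remark: TBS = tert-butyldimethylsilyl; Alk = (2Z,6Z)-1-(TBSO)-6-methyl-8-(phenylsulfonyl)octa-2,6-dien-2-yl. The epoxide carbon in 4, the sulfone-bearing carbon C6 in 18 and the α-carbon (future C15) in 22 form as mixtures and are written without configuration; all three are erased later.

**Route**

Step 1
Reactants: 1 nerol
Product: 3 neryl phenyl sulfone, via neryl bromide 2 (not isolated)
Conditions: PBr3, Et2O, −10 °C; then PhSO2Na, DMF, rt
Reagents that add atoms: sodium benzenesulfinate, [Na+].[O-]S(=O)c1ccccc1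
Why: PBr3 converts the primary allylic alcohol to the bromide and S-alkylation of the soft sulfinate anion (SN2) should give the sulfone without allylic transposition, so the Z alkene (future C7=C8) is kept.

Step 2
Reactants: 3 neryl phenyl sulfone
Product: 5 (4Z)-4-methyl-6-(phenylsulfonyl)hex-4-enal, via epoxide 4 (not isolated)
Conditions: mCPBA, CH2Cl2, 0 °C; then H5IO6, THF/H2O, 0 °C to rt
Reagents that add atoms: mCPBA, OOC(=O)c1cccc(Cl)c1
Why: The allylic sulfone deactivates the neighbouring alkene, so mCPBA (Prilezhaev epoxidation) should attack only the distal trisubstituted alkene, and periodic acid then opens and cleaves the epoxide (glycol cleavage) to the aldehyde carbon that becomes C11.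

Step 3
Reactants: 5 (4Z)-4-methyl-6-(phenylsulfonyl)hex-4-enal
Product: 6 ethyl (2Z,6Z)-2-iodo-6-methyl-8-(phenylsulfonyl)octa-2,6-dienoate
Conditions: Ph3P=CHCO2Et, N-iodosuccinimide, K2CO3, CH2Cl2, −20 °C; then 5, rt
Reagents that add atoms: ethyl (triphenylphosphoranylidene)acetate, CCOC(=O)C=P(c1ccccc1)(c1ccccc1)c1ccccc1; N-iodosuccinimide, O=C1CCC(=O)N1I
Why: Wittig olefination with the stabilised α-iodo ylide formed in the flask should place the ester trans to the chain and give the (Z)-α-iodoenoate, fixing the geometry of the future C11=C12 alkene on which the C11 configuration depends.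

Step 4
Reactants: 6 ethyl (2Z,6Z)-2-iodo-6-methyl-8-(phenylsulfonyl)octa-2,6-dienoate
Product: 7 (2Z,6Z)-2-iodo-6-methyl-8-(phenylsulfonyl)octa-2,6-dien-1-ol
Conditions: iBu2AlH, CH2Cl2, −78 °C
Reagents that add atoms: none
Why: iBu2AlH reduces the conjugated ester by 1,2-hydride addition to the primary allylic alcohol (the future CH2OH on C12) and should leave the vinyl iodide and the sulfone untouched.

Step 5
Reactants: 7 (2Z,6Z)-2-iodo-6-methyl-8-(phenylsulfonyl)octa-2,6-dien-1-ol
Product: 8 TBS ether of 7
Conditions: TBSCl, imidazole, CH2Cl2, rt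
Reagents that add atoms: tert-butyldimethylsilyl chloride, CC(C)(C)[Si](C)(C)Cl
Why: Silylation of the primary alcohol (substitution at silicon) gives a TBS ether that should survive the later base, hydride, metathesis and heating steps and is removed last.

Step 6
Reactants: 8 TBS ether of 7
Product: 9 (2Z,6Z)-2-(TBSO-methyl)-6-methyl-8-(phenylsulfonyl)octa-2,6-dienal
Conditions: Pd(PPh3)4 (cat.), CO (1 atm), Bu3SnH (slow addition), THF, 50 °C
Reagents that add atoms: carbon monoxide, [C-]#[O+]
Why: Stille-type reductive carbonylation (oxidative addition of the vinyl iodide to zerovalent palladium, CO insertion, hydride transfer from tin) should replace iodine by CHO with retention, so the formyl carbon (C13) stays cis to the chain.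

Step 7
Reactants: 9 (2Z,6Z)-2-(TBSO-methyl)-6-methyl-8-(phenylsulfonyl)octa-2,6-dienal
Product: 10 (4R,5Z,9Z)-5-(TBSO-methyl)-9-methyl-11-(phenylsulfonyl)undeca-1,5,9-trien-4-ol
Conditions: (+)-Ipc2B(allyl), Et2O, −78 °C; then NaOH, H2O2, 0 °C
Reagents that add atoms: (+)-B-allyldiisopinocampheylborane (from (−)-α-pinene), C=CCB([C@H]1C[C@H]2C[C@@H]([C@@H]1C)C2(C)C)[C@H]1C[C@H]2C[C@@H]([C@@H]1C)C2(C)C
Why: Brown allylation through a chair-like six-membered transition state should deliver allyl to the Re face of the enal and set C13 as R (reagent control), the single stereocentre from which all others are relayed.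

Step 8
Reactants: 10 (4R,5Z,9Z)-5-(TBSO-methyl)-9-methyl-11-(phenylsulfonyl)undeca-1,5,9-trien-4-ol
Product: 11 acrylate ester of 10
Conditions: acryloyl chloride, iPr2NEt, DMAP (cat.), CH2Cl2, −20 °C
Reagents that add atoms: acryloyl chloride, C=CC(=O)Cl
Why: DMAP-catalysed acylation of the secondary allylic alcohol installs the acrylate (C15 and the carboxyl carbon) without touching the stereocentre.

Step 9
Reactants: 11 acrylate ester of 10
Product: 12 (6R)-6-Alk-5,6-dihydro-2H-pyran-2-one
Conditions: second-generation Grubbs catalyst RuCl2(=CHPh)(PCy3)(H2IMes) (cat.), CH2Cl2, 40 °C, 5 mM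
Reagents that add atoms: none
Why: Ring-closing metathesis between the acrylate and the monosubstituted alkene should form the six-membered α,β-unsaturated lactone and release ethylene while the trisubstituted alkenes remain spectators.

Step 10
Reactants: 12 (6R)-6-Alk-5,6-dihydro-2H-pyran-2-one
Product: 14 (4S,6R)-4-allyl-6-Alk-tetrahydro-2H-pyran-2-one, via silyl ketene acetal 13 (not isolated)
Conditions: CH2=CHCH2MgBr, CuBr·SMe2, Me3SiCl, THF, −78 °C; aq. NH4Cl
Reagents that add atoms: allylmagnesium bromide, C=CC[Mg]Br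
Why: Me3SiCl-accelerated conjugate addition of allylcopper should occur by axial attack anti to the C13 alkenyl group of the half-chair dihydropyranone, setting C1 trans to it (substrate control), and the silyl ketene acetal is hydrolysed on work-up.

Step 11
Reactants: 14 (4S,6R)-4-allyl-6-Alk-tetrahydro-2H-pyran-2-one
Product: 15 (4S,6R)-4-[(2E)-3-methyl-4-oxobut-2-en-1-yl]-6-Alk-tetrahydro-2H-pyran-2-one
Conditions: methacrolein, second-generation Hoveyda–Grubbs catalyst RuCl2(=CH-C6H4-2-OiPr)(H2IMes) (cat.), CH2Cl2, 40 °C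
Reagents that add atoms: methacrolein, CC(=C)C=O
Why: Olefin cross metathesis of the only monosubstituted alkene with methacrolein should give the conjugated trisubstituted enal with E geometry (C3=C4), the existing trisubstituted alkenes being far less reactive.

Step 12
Reactants: 15 (4S,6R)-4-[(2E)-3-methyl-4-oxobut-2-en-1-yl]-6-Alk-tetrahydro-2H-pyran-2-one
Product: 16 (4S,6R)-4-[(2E)-4-hydroxy-3-methylbut-2-en-1-yl]-6-Alk-tetrahydro-2H-pyran-2-one
Conditions: NaBH4, CeCl3·7H2O, MeOH, −40 °C
Reagents that add atoms: none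
Why: Luche reduction should reduce the enal 1,2 to the allylic alcohol at C5 and leave the lactone intact.

Step 13
Reactants: 16 (4S,6R)-4-[(2E)-4-hydroxy-3-methylbut-2-en-1-yl]-6-Alk-tetrahydro-2H-pyran-2-one
Product: 17 (4S,6R)-4-[(2E)-4-bromo-3-methylbut-2-en-1-yl]-6-Alk-tetrahydro-2H-pyran-2-one
Conditions: CBr4, PPh3, CH2Cl2, 0 °C
Reagents that add atoms: carbon tetrabromide, BrC(Br)(Br)Br
Why: Appel bromination converts the primary allylic alcohol to the bromide by SN2 under neutral conditions, keeping the E alkene and the silyl ether.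

Step 14
Reactants: 17 (4S,6R)-4-[(2E)-4-bromo-3-methylbut-2-en-1-yl]-6-Alk-tetrahydro-2H-pyran-2-one
Product: 18 bridged sulfone lactone (1S,3E,7Z,11Z,13R)-12-(TBSO-methyl)-4,8-dimethyl-6-(phenylsulfonyl)-14-oxabicyclo[11.3.1]heptadeca-3,7,11-trien-15-one
Conditions: LiN(SiMe3)2 (1.05 equiv, slow addition), THF, −78 to 0 °C, 1 mM
Reagents that add atoms: none
Why: One equivalent of LiN(SiMe3)2 should deprotonate only the allylic sulfone, and intramolecular SN2 alkylation of this carbanion by the allylic bromide at high dilution closes the 14-membered carbocycle (C5–C6 bond), the classical macrocyclisation of 1,5-polyene chains; the new centre at C6 is inconsequential.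

Step 15
Reactants: 18 bridged sulfone lactone
Product: 19 bridged lactone (1S,3E,7Z,11Z,13R)-12-(TBSO-methyl)-4,8-dimethyl-14-oxabicyclo[11.3.1]heptadeca-3,7,11-trien-15-one
Conditions: SmI2, HMPA, THF/MeOH, −20 °C
Reagents that add atoms: none
Why: Single-electron reductive desulfonylation by SmI2/HMPA should cleave the C6–S bond at low temperature and protonate C6 while leaving the lactone and the silyl ether intact.

Step 16
Reactants: 20 5-bromo-2-methylpent-2-ene
Product: 21 5-iodo-2-methylpent-2-ene
Conditions: NaI, acetone, reflux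
Reagents that add atoms: sodium iodide, [Na+].[I-]
Why: Finkelstein halide exchange, driven by precipitation of NaBr from acetone, gives the more reactive primary iodide.

Step 17
Reactants: 19 bridged lactone; 21 5-iodo-2-methylpent-2-ene
Product: 22 bridged α-homoprenyl lactone (1S,3E,7Z,11Z,13R)-12-(TBSO-methyl)-4,8-dimethyl-16-(4-methylpent-3-en-1-yl)-14-oxabicyclo[11.3.1]heptadeca-3,7,11-trien-15-one
Conditions: LiN(iPr)2, THF, −78 °C; then 21, HMPA, −78 to −30 °C
Reagents that add atoms: none
Why: SN2 alkylation of the lithium lactone enolate with the primary iodide installs the homoprenyl chain at the future C15, whose configuration does not matter because this carbon becomes trigonal in the key step.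

Step 18
Reactants: 22 bridged α-homoprenyl lactone
Product: 25 TBS-protected acid (1S,3E,7Z,11S,15S)-12-(TBSO-methyl)-4,8-dimethyl-15-(4-methylpent-3-en-1-yl)bicyclo[9.3.1]pentadeca-3,7,12-triene-15-carboxylic acid, via silyl ketene acetal 23 (not isolated), via trimethylsilyl ester 24 (not isolated)
Conditions: LiN(iPr)2, Me3SiCl/Et3N (in situ quench), THF, −78 °C to rt; then toluene, 100 °C; then aq. NH4Cl
Reagents that add atoms: none
Why: LiN(iPr)2 forms the lactone enolate, O-silylation gives the cyclic silyl ketene acetal 23, and on heating a concerted suprafacial [3,3]-sigmatropic shift (Ireland–Claisen) joins C15 to C11 while the C13–O bond breaks and the alkene moves from C11=C12 to C12=C13, giving silyl ester 24, which hydrolyses on work-up. The closest known reaction type is the lactone-enolate Claisen ring contraction of 6-alkenyl δ-lactone silyl ketene acetals to cyclohex-3-enecarboxylic acids (and its oxygen analogue, the dioxanone-to-dihydropyran rearrangement), here run transannularly. Ring A is closed as a six-membered carbocycle from four lactone carbons (C15, C1, C14, C13) and the two alkene carbons (C12, C11) through a boat-like, bicyclo[2.2.2]-type transition state, and the same bond contracts the 14-membered carbocycle to ring B. C15 is set because the new bond can only form on the lactone face that carries the C13 alkenyl group, which leaves CO2H cis to the C1–C2 bond; C11 is set by the Z geometry of the C11=C12 alkene in the enforced boat, which puts C10 trans to CO2H; C13 is destroyed and C1 is untouched. The step needs a boat-only topology, a single ketene acetal geometry and O- rather than C-silylation: the two-carbon tether C14–C1 excludes a chair, the enolate is endocyclic, and the in situ Me3SiCl/Et3N quench favours O-silylation.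

Step 19
Reactants: 25 TBS-protected acid
Product: 26 target acid (1S,3E,7Z,11S,15S)-12-(hydroxymethyl)-4,8-dimethyl-15-(4-methylpent-3-en-1-yl)bicyclo[9.3.1]pentadeca-3,7,12-triene-15-carboxylic acid
Conditions: Bu4NF, THF, 0 °C to rt; aq. NH4Cl
Reagents that add atoms: none
Why: Fluoride cleaves the primary TBS ether (attack at silicon) to free the hydroxymethyl group, and lactonisation onto the acid is not expected because it would force the ring A alkene to a bridgehead.

**Compound list**
1 | nerol, (2Z)-3,7-dimethylocta-2,6-dien-1-ol | CC(C)=CCC/C(C)=C\CO | starting material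
2 | neryl bromide, (2Z)-1-bromo-3,7-dimethylocta-2,6-diene | CC(C)=CCC/C(C)=C\CBr | intermediate
3 | neryl phenyl sulfone, {[(2Z)-3,7-dimethylocta-2,6-dien-1-yl]sulfonyl}benzene | CC(C)=CCC/C(C)=C\CS(=O)(=O)c1ccccc1 | intermediate
4 | 6,7-epoxide of 3 (racemic), 2,2-dimethyl-3-[(3Z)-3-methyl-5-(phenylsulfonyl)pent-3-en-1-yl]oxirane | CC1(C)OC1CC/C(C)=C\CS(=O)(=O)c1ccccc1 | intermediate
5 | (4Z)-4-methyl-6-(phenylsulfonyl)hex-4-enal | O=CCC/C(C)=C\CS(=O)(=O)c1ccccc1 | intermediate
6 | ethyl (2Z,6Z)-2-iodo-6-methyl-8-(phenylsulfonyl)octa-2,6-dienoate | CCOC(=O)/C(I)=C/CC/C(C)=C\CS(=O)(=O)c1ccccc1 | intermediate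
7 | (2Z,6Z)-2-iodo-6-methyl-8-(phenylsulfonyl)octa-2,6-dien-1-ol | OC/C(I)=C/CC/C(C)=C\CS(=O)(=O)c1ccccc1 | intermediate
8 | TBS ether of 7, tert-butyl{[(2Z,6Z)-2-iodo-6-methyl-8-(phenylsulfonyl)octa-2,6-dien-1-yl]oxy}dimethylsilane | CC(C)(C)[Si](C)(C)OC/C(I)=C/CC/C(C)=C\CS(=O)(=O)c1ccccc1 | intermediate
9 | (2Z,6Z)-2-(TBSO-methyl)-6-methyl-8-(phenylsulfonyl)octa-2,6-dienal (CHO cis to the chain) | O=C/C(CO[Si](C)(C)C(C)(C)C)=C\CC/C(C)=C\CS(=O)(=O)c1ccccc1 | intermediate
10 | (4R,5Z,9Z)-5-(TBSO-methyl)-9-methyl-11-(phenylsulfonyl)undeca-1,5,9-trien-4-ol | C=CC[C@@H](O)/C(CO[Si](C)(C)C(C)(C)C)=C\CC/C(C)=C\CS(=O)(=O)c1ccccc1 | intermediate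
11 | acrylate ester of 10 | C=CC[C@@H](OC(=O)C=C)/C(CO[Si](C)(C)C(C)(C)C)=C\CC/C(C)=C\CS(=O)(=O)c1ccccc1 | intermediate
12 | (6R)-6-Alk-5,6-dihydro-2H-pyran-2-one | O=C1C=CC[C@@H](O1)/C(CO[Si](C)(C)C(C)(C)C)=C\CC/C(C)=C\CS(=O)(=O)c1ccccc1 | intermediate
13 | silyl ketene acetal, (2R,4S)-4-allyl-2-Alk-6-(trimethylsilyloxy)-3,4-dihydro-2H-pyran | C[Si](C)(C)OC1=C[C@@H](CC=C)C[C@@H](O1)/C(CO[Si](C)(C)C(C)(C)C)=C\CC/C(C)=C\CS(=O)(=O)c1ccccc1 | intermediate
14 | (4S,6R)-4-allyl-6-Alk-tetrahydro-2H-pyran-2-one (trans) | O=C1C[C@@H](CC=C)C[C@@H](O1)/C(CO[Si](C)(C)C(C)(C)C)=C\CC/C(C)=C\CS(=O)(=O)c1ccccc1 | intermediate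
15 | (4S,6R)-4-[(2E)-3-methyl-4-oxobut-2-en-1-yl]-6-Alk-tetrahydro-2H-pyran-2-one | O=C1C[C@@H](C/C=C(\C)C=O)C[C@@H](O1)/C(CO[Si](C)(C)C(C)(C)C)=C\CC/C(C)=C\CS(=O)(=O)c1ccccc1 | intermediate
16 | (4S,6R)-4-[(2E)-4-hydroxy-3-methylbut-2-en-1-yl]-6-Alk-tetrahydro-2H-pyran-2-one | O=C1C[C@@H](C/C=C(\C)CO)C[C@@H](O1)/C(CO[Si](C)(C)C(C)(C)C)=C\CC/C(C)=C\CS(=O)(=O)c1ccccc1 | intermediate
17 | (4S,6R)-4-[(2E)-4-bromo-3-methylbut-2-en-1-yl]-6-Alk-tetrahydro-2H-pyran-2-one | O=C1C[C@@H](C/C=C(\C)CBr)C[C@@H](O1)/C(CO[Si](C)(C)C(C)(C)C)=C\CC/C(C)=C\CS(=O)(=O)c1ccccc1 | intermediate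
18 | bridged sulfone lactone, (1S,3E,7Z,11Z,13R)-12-(TBSO-methyl)-4,8-dimethyl-6-(phenylsulfonyl)-14-oxabicyclo[11.3.1]heptadeca-3,7,11-trien-15-one (C6 epimers) | O=C1C[C@@H]2C[C@@H](O1)/C(CO[Si](C)(C)C(C)(C)C)=C\CC/C(C)=C\C(S(=O)(=O)c1ccccc1)C/C(C)=C/C2 | intermediate
19 | bridged lactone, (1S,3E,7Z,11Z,13R)-12-(TBSO-methyl)-4,8-dimethyl-14-oxabicyclo[11.3.1]heptadeca-3,7,11-trien-15-one | O=C1C[C@@H]2C[C@@H](O1)/C(CO[Si](C)(C)C(C)(C)C)=C\CC/C(C)=C\CC/C(C)=C/C2 | intermediate
20 | 5-bromo-2-methylpent-2-ene | CC(C)=CCCBr | starting material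
21 | 5-iodo-2-methylpent-2-ene | CC(C)=CCCI | intermediate
22 | bridged α-homoprenyl lactone, (1S,3E,7Z,11Z,13R)-12-(TBSO-methyl)-4,8-dimethyl-16-(4-methylpent-3-en-1-yl)-14-oxabicyclo[11.3.1]heptadeca-3,7,11-trien-15-one (C16 epimers) | O=C1C(CCC=C(C)C)[C@@H]2C[C@@H](O1)/C(CO[Si](C)(C)C(C)(C)C)=C\CC/C(C)=C\CC/C(C)=C/C2 | intermediate
23 | silyl ketene acetal of 22 (15-trimethylsilyloxy-14-oxabicyclo[11.3.1]heptadeca-3,7,11,15-tetraene) | C[Si](C)(C)OC1=C(CCC=C(C)C)[C@@H]2C[C@@H](O1)/C(CO[Si](C)(C)C(C)(C)C)=C\CC/C(C)=C\CC/C(C)=C/C2 | intermediate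
24 | trimethylsilyl ester of 25 | CC(C)=CCC[C@]1(C(=O)O[Si](C)(C)C)[C@@H]2CC=C(CO[Si](C)(C)C(C)(C)C)[C@@H]1CC/C(C)=C\CC/C(C)=C/C2 | intermediate
25 | TBS-protected acid, (1S,3E,7Z,11S,15S)-12-(TBSO-methyl)-4,8-dimethyl-15-(4-methylpent-3-en-1-yl)bicyclo[9.3.1]pentadeca-3,7,12-triene-15-carboxylic acid | CC(C)=CCC[C@]1(C(=O)O)[C@@H]2CC=C(CO[Si](C)(C)C(C)(C)C)[C@@H]1CC/C(C)=C\CC/C(C)=C/C2 | intermediate
26 | (1S,3E,7Z,11S,15S)-12-(hydroxymethyl)-4,8-dimethyl-15-(4-methylpent-3-en-1-yl)bicyclo[9.3.1]pentadeca-3,7,12-triene-15-carboxylic acid | CC(C)=CCC[C@]1(C(=O)O)[C@@H]2CC=C(CO)[C@@H]1CC/C(C)=C\CC/C(C)=C/C2 | target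

**Step count and risks**
Total step count: 19. Longest linear sequence: 18 steps (steps 1–15 and 17–19; step 16 is a one-step side branch).

Most likely to fail, in this order:

1. Step 18 (key step). What may go wrong: slow or incomplete enolisation of the α-branched lactone, C-silylation, or fragmentation of the ketene acetal before the strained boat array is reached. Fallback (palladium-mediated transannular allylic alkylation; same bond, ring A still closed last): it sets out from 22. Ring opening with LiOCH2CH2SiMe3 (THF, 0 °C) would give the 2-(trimethylsilyl)ethyl hydroxy ester F1, which is acylated in the same flask with ClCO2Me/pyridine to the allylic methyl carbonate F2. Enolisation of F2 with LiN(iPr)2/LiCl (THF, −78 °C) and addition of Pd(PPh3)4 should ionise the carbonate with inversion and let the tethered ester enolate attack the far allyl terminus C11 anti to palladium (net retention, the same facial outcome at C11 as the sigmatropic route), closing ring A to the 2-(trimethylsilyl)ethyl ester F3. The C15 configuration is then no longer enforced by a cyclic array, so epimers may have to be separated. Bu4NF removes both silicon groups of F3, and the sequence comes back to the route at 26.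

2. Step 14. What may go wrong: competing enolisation of the lactone followed by intramolecular C-alkylation by the allylic bromide, or intermolecular alkylation instead of ring closure. Fallback (ring closure by olefin metathesis instead of alkylation): it sets out from 14. Deprotonation of the sulfone (LiN(SiMe3)2, THF, −78 °C) and alkylation with 3-bromo-2-methylpropene would give the methallylated sulfone F4. Ring-closing metathesis between its allyl and methallyl groups (second-generation Grubbs catalyst RuCl2(=CHPh)(PCy3)(H2IMes), toluene, 80 °C, 1 mM) should form the C3=C4 alkene and comes back to the route at 18. The E/Z ratio is then under thermodynamic control, and the isomers would be separated at 18 or 19.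

3. Step 15. What may go wrong: allylic transposition or E/Z scrambling of the C7=C8 alkene in the allyl radical or anion formed by electron transfer, and reductive cleavage of the allylic lactone C13–O bond. Fallback (hydride delivery through a π-allyl palladium complex on a lactone-free substrate): it sets out from 18. Saponification (LiOH, THF/H2O) would give the sulfonyl hydroxy acid F5, whose carboxylate and allylic alkoxide resist both the hydride and zerovalent palladium. PdCl2(dppp)/LiBHEt3 (THF, 0 °C) should replace the sulfonyl group by hydrogen with retention of alkene position and geometry to give the hydroxy acid F6. Yamaguchi lactonisation (2,4,6-trichlorobenzoyl chloride, Et3N; then DMAP, toluene) comes back to the route at 19.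

**Further compounds**
F1 | step 18 | 2-(trimethylsilyl)ethyl hydroxy ester from ring opening of 22 | C[Si](C)(C)CCOC(=O)C(CCC=C(C)C)[C@@H]1C[C@@H](O)/C(CO[Si](C)(C)C(C)(C)C)=C\CC/C(C)=C\CC/C(C)=C/C1
F2 | step 18 | allylic methyl carbonate of F1 (carbonate on the C13 oxygen) | C[Si](C)(C)CCOC(=O)C(CCC=C(C)C)[C@@H]1C[C@@H](OC(=O)OC)/C(CO[Si](C)(C)C(C)(C)C)=C\CC/C(C)=C\CC/C(C)=C/C1
F3 | step 18 | 2-(trimethylsilyl)ethyl ester of 25 | CC(C)=CCC[C@]1(C(=O)OCC[Si](C)(C)C)[C@@H]2CC=C(CO[Si](C)(C)C(C)(C)C)[C@@H]1CC/C(C)=C\CC/C(C)=C/C2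
F4 | step 14 | methallylated sulfone of 14 (2-methylallyl group on the sulfone-bearing carbon C6) | O=C1C[C@@H](CC=C)C[C@@H](O1)/C(CO[Si](C)(C)C(C)(C)C)=C\CC/C(C)=C\C(CC(C)=C)S(=O)(=O)c1ccccc1
F5 | step 15 | sulfonyl hydroxy acid from saponification of 18 | OC(=O)C[C@@H]1C[C@@H](O)/C(CO[Si](C)(C)C(C)(C)C)=C\CC/C(C)=C\C(S(=O)(=O)c2ccccc2)C/C(C)=C/C1
F6 | step 15 | desulfonylated hydroxy acid (seco acid of 19) | OC(=O)C[C@@H]1C[C@@H](O)/C(CO[Si](C)(C)C(C)(C)C)=C\CC/C(C)=C\CC/C(C)=C/C1
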